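**Retrosynthetic overview**
1. Target 29 ← bicyclic furanone 23 by C8 desilylation/methacrylation, unmasking of the 11(13)-methylene (carried as its Me2N adduct) and C15–O desilylation.
2. 23 ← acyclic ynal–methyl ketone 21 in one carbene-catalysed cascade: acyl-anion addition of C1 to the C10 ketone closes the ten-membered carbocycle (C1–C10), then the C10 alkoxide adds to C3 and closes the 3(2H)-furanone (O–C3).
3. Enabling feature: the furanone ring (O, C3, C2, C1, C10) is an α′-hydroxy-ynone retron. The C1 ketone lies between the oxygen-bearing quaternary C10 (an acyloin bond) and the enol-ether carbon C3, which is 1,4 to that oxygen. The cis C4=C5 bond and the trans-fused lactone ring (O, C12, C11, C7, C6) fold the chain.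
4. 21 ← Sonogashira coupling (C3–C4) on the Z-iodide 18 ← Wittig/α-iodination on aldehyde 13 ← proline aldol with acetone (C8–C9) on aldehyde 8 ← anti vinyl addition/Mannich trapping on the (S)-butenolide 2.
5. Ring order: γ-lactone (chiral pool), then ten-membered carbocycle, then furanone (the last two in the key step).

Key step: step 13

Remark: atoms are numbered as in germacranolides (C1–C10 ring, C11–C13 lactone carbons, C14 methyl on C10, C15 on C4). The target is taken as the (6R,7R,8R,10R,4Z) isomer drawn, and C11 of the Me2N-masked intermediates is a transient stereocentre.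

**Step 1**
Reactants: 1 (S)-5-(hydroxymethyl)furan-2(5H)-one
Product: 2 (S)-5-{[(triethylsilyl)oxy]methyl}furan-2(5H)-one
Conditions: TESCl, imidazole, CH2Cl2, 0 °C to rt
Reagents that add atoms: chlorotriethylsilane, CC[Si](Cl)(CC)CC
Why: Standard silylation of the primary alcohol; C6 comes unchanged from the chiral pool.

**Step 2**
Reactants: 2 (S)-5-{[(triethylsilyl)oxy]methyl}furan-2(5H)-one; 3 vinylmagnesium bromide; 4 N,N-dimethylmethyleneiminium iodide (Eschenmoser's salt)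
Product: 6 (3R,4S,5S)-3-[(dimethylamino)methyl]-5-{[(triethylsilyl)oxy]methyl}-4-vinyldihydrofuran-2(3H)-one, via silyl ketene acetal 5 (not isolated)
Conditions: 3, CuBr·SMe2 (10 mol%), TMSCl, THF, −78 °C; then 4, CH2Cl2, −78 °C to rt
Reagents that add atoms: none
Why: Copper-catalysed conjugate addition of the vinyl Grignard reagent anti to the C6 CH2OTES group should set C7 (trans), and Mukaiyama–Mannich trapping of the silyl ketene acetal anti to the new vinyl group sets C11 and installs the Me2NCH2 group as a masked exo-methylene.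

**Step 3**
Reactants: 6 (3R,4S,5S)-3-[(dimethylamino)methyl]-5-{[(triethylsilyl)oxy]methyl}-4-vinyldihydrofuran-2(3H)-one
Product: 8 (2S,3S,4R)-4-[(dimethylamino)methyl]-5-oxo-2-{[(triethylsilyl)oxy]methyl}tetrahydrofuran-3-carbaldehyde, via diol 7 (not isolated)
Conditions: OsO4 (2 mol%), NaIO4, 2,6-lutidine, dioxane/H2O (3:1), rt
Reagents that add atoms: sodium periodate, [Na+].[O-][I](=O)(=O)=O
Why: Lemieux–Johnson cleavage (dihydroxylation, then glycol cleavage) of the only alkene should give the C8 aldehyde, the lutidine buffer sparing the amine and the C7 centre.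

**Step 4**
Reactants: 8 (2S,3S,4R)-4-[(dimethylamino)methyl]-5-oxo-2-{[(triethylsilyl)oxy]methyl}tetrahydrofuran-3-carbaldehyde; 9 acetone
Product: 10 (3R,4R,5S)-3-[(dimethylamino)methyl]-4-[(1R)-1-hydroxy-3-oxobutyl]-5-{[(triethylsilyl)oxy]methyl}dihydrofuran-2(3H)-one
Conditions: L-proline (30 mol%), acetone/DMSO (1:4), 4 °C
Reagents that add atoms: none
Why: Proline-catalysed direct aldol reaction (enamine catalysis) on an α-branched aldehyde; the acetone enamine should attack the Re face under catalyst control and set C8 as R.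

**Step 5**
Reactants: 10 (3R,4R,5S)-3-[(dimethylamino)methyl]-4-[(1R)-1-hydroxy-3-oxobutyl]-5-{[(triethylsilyl)oxy]methyl}dihydrofuran-2(3H)-one
Product: 11 (3R,4S,5S)-3-[(dimethylamino)methyl]-4-{(1R)-3-oxo-1-[(triethylsilyl)oxy]butyl}-5-{[(triethylsilyl)oxy]methyl}dihydrofuran-2(3H)-one
Conditions: TESCl, imidazole, DMAP (cat.), DMF, 0 °C to rt
Reagents that add atoms: chlorotriethylsilane, CC[Si](Cl)(CC)CC
Why: Silylation turns the C8 hydroxyl into an ether that is a poor β-leaving group next to the C10 ketone in the later basic steps.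

**Step 6**
Reactants: 11 (3R,4S,5S)-3-[(dimethylamino)methyl]-4-{(1R)-3-oxo-1-[(triethylsilyl)oxy]butyl}-5-{[(triethylsilyl)oxy]methyl}dihydrofuran-2(3H)-one
Product: 13 (2S,3S,4R)-4-[(dimethylamino)methyl]-5-oxo-3-{(1R)-3-oxo-1-[(triethylsilyl)oxy]butyl}tetrahydrofuran-2-carbaldehyde, via alkoxysulfonium chloride 12 (not isolated)
Conditions: (COCl)2, DMSO, CH2Cl2, −78 to −40 °C; then Et3N, −78 to 0 °C
Reagents that add atoms: none
Why: Swern conditions oxidise a primary triethylsilyl ether directly to the aldehyde (the chlorosulfonium salt displaces silicon from the less hindered oxygen) while the secondary C8 ether should stay, so deprotection and oxidation are one step.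

**Step 7**
Reactants: 13 (2S,3S,4R)-4-[(dimethylamino)methyl]-5-oxo-3-{(1R)-3-oxo-1-[(triethylsilyl)oxy]butyl}tetrahydrofuran-2-carbaldehyde; 14 (triphenylphosphoranylidene)acetaldehyde
Product: 15 (E)-3-[(2R,3S,4R)-4-[(dimethylamino)methyl]-5-oxo-3-{(1R)-3-oxo-1-[(triethylsilyl)oxy]butyl}tetrahydrofuran-2-yl]acrylaldehyde
Conditions: toluene, 40 °C
Reagents that add atoms: none
Why: Wittig reaction of the stabilised formyl ylide with the aldehyde (the ketone is left alone) should give the E enal, the two ylide carbons becoming C4 and C15.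

**Step 8**
Reactants: 15 (E)-3-[(2R,3S,4R)-4-[(dimethylamino)methyl]-5-oxo-3-{(1R)-3-oxo-1-[(triethylsilyl)oxy]butyl}tetrahydrofuran-2-yl]acrylaldehyde
Product: 16 (Z)-3-[(2S,3S,4R)-4-[(dimethylamino)methyl]-5-oxo-3-{(1R)-3-oxo-1-[(triethylsilyl)oxy]butyl}tetrahydrofuran-2-yl]-2-iodoacrylaldehyde
Conditions: I2, pyridine, CH2Cl2, 0 °C to rt
Reagents that add atoms: iodine, II
Why: α-Iodination of the enal (conjugate addition of pyridine, iodination of the enolate, elimination) should give the more stable Z α-iodoenal, with iodine cis to C6 and the formyl group trans.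

**Step 9**
Reactants: 16 (Z)-3-[(2S,3S,4R)-4-[(dimethylamino)methyl]-5-oxo-3-{(1R)-3-oxo-1-[(triethylsilyl)oxy]butyl}tetrahydrofuran-2-yl]-2-iodoacrylaldehyde
Product: 17 (3R,4S,5S)-3-[(dimethylamino)methyl]-5-[(Z)-3-hydroxy-2-iodoprop-1-en-1-yl]-4-{(1R)-3-oxo-1-[(triethylsilyl)oxy]butyl}dihydrofuran-2(3H)-one
Conditions: NaBH(OAc)3, THF, rt
Reagents that add atoms: none
Why: Triacetoxyborohydride reduces the aldehyde 1,2 and should leave the C10 methyl ketone, the lactone and the vinyl iodide untouched.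

**Step 10**
Reactants: 17 (3R,4S,5S)-3-[(dimethylamino)methyl]-5-[(Z)-3-hydroxy-2-iodoprop-1-en-1-yl]-4-{(1R)-3-oxo-1-[(triethylsilyl)oxy]butyl}dihydrofuran-2(3H)-one
Product: 18 (3R,4S,5S)-5-[(Z)-3-{[tert-butyl(diphenyl)silyl]oxy}-2-iodoprop-1-en-1-yl]-3-[(dimethylamino)methyl]-4-{(1R)-3-oxo-1-[(triethylsilyl)oxy]butyl}dihydrofuran-2(3H)-one
Conditions: TBDPSCl, imidazole, CH2Cl2, rt
Reagents that add atoms: tert-butyl(chloro)diphenylsilane, CC(C)(C)[Si](Cl)(c1ccccc1)c1ccccc1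
Why: Silylation of the primary allylic C15 alcohol with a group that outlasts the later acidic removal of the C8 triethylsilyl ether.

**Step 11**
Reactants: 18 (3R,4S,5S)-5-[(Z)-3-{[tert-butyl(diphenyl)silyl]oxy}-2-iodoprop-1-en-1-yl]-3-[(dimethylamino)methyl]-4-{(1R)-3-oxo-1-[(triethylsilyl)oxy]butyl}dihydrofuran-2(3H)-one; 19 prop-2-yn-1-ol
Product: 20 (3R,4S,5R)-5-[(E)-2-({[tert-butyl(diphenyl)silyl]oxy}methyl)-5-hydroxypent-1-en-3-yn-1-yl]-3-[(dimethylamino)methyl]-4-{(1R)-3-oxo-1-[(triethylsilyl)oxy]butyl}dihydrofuran-2(3H)-one (alkyne cis to C6)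
Conditions: Pd(PPh3)2Cl2 (5 mol%), CuI (10 mol%), Et3N, THF, rt
Reagents that add atoms: none
Why: Sonogashira coupling at the vinyl iodide forms C3–C4 with retention of the double-bond geometry.

**Step 12**
Reactants: 20 (3R,4S,5R)-5-[(E)-2-({[tert-butyl(diphenyl)silyl]oxy}methyl)-5-hydroxypent-1-en-3-yn-1-yl]-3-[(dimethylamino)methyl]-4-{(1R)-3-oxo-1-[(triethylsilyl)oxy]butyl}dihydrofuran-2(3H)-one
Product: 21 (E)-4-({[tert-butyl(diphenyl)silyl]oxy}methyl)-5-[(2R,3S,4R)-4-[(dimethylamino)methyl]-5-oxo-3-{(1R)-3-oxo-1-[(triethylsilyl)oxy]butyl}tetrahydrofuran-2-yl]pent-4-en-2-ynal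
Conditions: MnO2, CH2Cl2, rt
Reagents that add atoms: none
Why: MnO2 oxidises the only free (propargylic) alcohol to the ynal under neutral conditions; 21 should be used at once.

**Step 13**
Reactants: 21 (E)-4-({[tert-butyl(diphenyl)silyl]oxy}methyl)-5-[(2R,3S,4R)-4-[(dimethylamino)methyl]-5-oxo-3-{(1R)-3-oxo-1-[(triethylsilyl)oxy]butyl}tetrahydrofuran-2-yl]pent-4-en-2-ynal
Product: 23 (4Z,6R,7S,8R,10R,11R)-15-{[tert-butyl(diphenyl)silyl]oxy}-13-(dimethylamino)-3,10-epoxy-1-oxo-8-[(triethylsilyl)oxy]germacra-2,4-dien-12,6-olide, via ten-membered hydroxy ynone 22 (not isolated)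
Conditions: aminoindanol-derived N-C6F5 triazolium tetrafluoroborate (20 mol%), i-Pr2NEt (0.2 equiv), 4 Å MS, toluene (0.002 M, slow addition of 21), 40 °C
Reagents that add atoms: none
Why: Proposed new method: the triazolylidene adds to the ynal carbon C1 and proton transfer gives the alkynyl Breslow intermediate, whose C1 adds as an acyl anion to the C10 methyl ketone; release of the carbene leaves the ten-membered α-hydroxy ynone 22, whose C10 alkoxide adds to C3 and, after protonation at C2, gives the 3(2H)-furanone, so that C1–C10 and O–C3 form in one flask. The closest known reactions are the carbene-catalysed intramolecular aldehyde–ketone crossed benzoin reaction (established for five- and six-membered rings with unactivated ketones) and the base- or gold-catalysed cyclisation of α′-hydroxy ynones to 3(2H)-furanones; new are the ring size and the ynal donor. The carbocycle closes 10-exo-trig (C1 onto the exocyclic C10=O) and the furanone 5-endo-dig (oxygen onto C3 of the ring alkyne), the second closure being irreversible and draining the reversible benzoin equilibrium. C10 is the only new stereocentre and is set by the ketone face attacked, under control of the chiral triazolylidene (enantiomer to be chosen by screening) and of the chain folded by the cis C4=C5 bond and the trans-fused lactone, while a mis-set epimer of 22 can return by retro-benzoin. The step needs aldehyde-donor/ketone-acceptor chemoselectivity and C-attack instead of redox isomerisation: there is one non-enolisable aldehyde and one ketone, every hydroxyl is silylated so no acyl azolium can be trapped, the methylene lactone is masked so no Stetter or polymerisation acceptor is present, the C8 oxygen is a silyl ether and a poor β-leaving group, and high dilution suppresses ynal dimerisation.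

**Step 14**
Reactants: 23 (4Z,6R,7S,8R,10R,11R)-15-{[tert-butyl(diphenyl)silyl]oxy}-13-(dimethylamino)-3,10-epoxy-1-oxo-8-[(triethylsilyl)oxy]germacra-2,4-dien-12,6-olide
Product: 24 (4Z,6R,7R,8R,10R,11R)-15-{[tert-butyl(diphenyl)silyl]oxy}-13-(dimethylamino)-3,10-epoxy-8-hydroxy-1-oxogermacra-2,4-dien-12,6-olide
Conditions: AcOH/THF/H2O (3:1:1), rt
Reagents that add atoms: none
Why: Acid hydrolysis should remove the secondary triethylsilyl ether far faster than the primary tert-butyldiphenylsilyl ether.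

**Step 15**
Reactants: 24 (4Z,6R,7R,8R,10R,11R)-15-{[tert-butyl(diphenyl)silyl]oxy}-13-(dimethylamino)-3,10-epoxy-8-hydroxy-1-oxogermacra-2,4-dien-12,6-olide; 25 methacrylic anhydride
Product: 26 (4Z,6R,7R,8R,10R,11R)-15-{[tert-butyl(diphenyl)silyl]oxy}-13-(dimethylamino)-3,10-epoxy-8-(methacryloyloxy)-1-oxogermacra-2,4-dien-12,6-olide
Conditions: Et3N, DMAP (cat.), CH2Cl2, 0 °C to rt
Reagents that add atoms: none
Why: DMAP-catalysed acylation of the C8 alcohol, the only free hydroxyl.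

**Step 16**
Reactants: 26 (4Z,6R,7R,8R,10R,11R)-15-{[tert-butyl(diphenyl)silyl]oxy}-13-(dimethylamino)-3,10-epoxy-8-(methacryloyloxy)-1-oxogermacra-2,4-dien-12,6-olide
Product: 28 (4Z,6R,7R,8R,10R)-15-{[tert-butyl(diphenyl)silyl]oxy}-3,10-epoxy-8-(methacryloyloxy)-1-oxogermacra-2,4,11(13)-trien-12,6-olide, via trimethylammonium iodide 27 (not isolated)
Conditions: MeI, MeCN, rt; then NaHCO3, H2O, rt
Reagents that add atoms: none
Why: N-Methylation makes the amine a leaving group and mild base eliminates trimethylamine (E1cB through H11, the only β-hydrogen), which should regenerate the 11(13)-methylene lactone and erase the C11 centre.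

**Step 17**
Reactants: 28 (4Z,6R,7R,8R,10R)-15-{[tert-butyl(diphenyl)silyl]oxy}-3,10-epoxy-8-(methacryloyloxy)-1-oxogermacra-2,4,11(13)-trien-12,6-olide
Product: 29 (4Z,6R,7R,8R,10R)-3,10-epoxy-15-hydroxy-8-(methacryloyloxy)-1-oxogermacra-2,4,11(13)-trien-12,6-olide (target)
Conditions: HF·pyridine, pyridine, THF, 0 °C to rt
Reagents that add atoms: none
Why: Buffered fluoride cleavage of the silyl ether, conditions that the three Michael acceptors should tolerate.

**Compound list**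
1 | (S)-5-(hydroxymethyl)furan-2(5H)-one | OC[C@H]1OC(=O)C=C1 | starting material
2 | (S)-5-{[(triethylsilyl)oxy]methyl}furan-2(5H)-one | CC[Si](CC)(CC)OC[C@H]1OC(=O)C=C1 | intermediate
3 | vinylmagnesium bromide | C=C[Mg]Br | starting material
4 | N,N-dimethylmethyleneiminium iodide (Eschenmoser's salt) | C[N+](C)=C.[I-] | starting material
5 | triethyl{[(2S,3S)-5-[(trimethylsilyl)oxy]-3-vinyl-2,3-dihydrofuran-2-yl]methoxy}silane (silyl ketene acetal) | CC[Si](CC)(CC)OC[C@H]1OC(O[Si](C)(C)C)=C[C@@H]1C=C | intermediate (not isolated)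
6 | (3R,4S,5S)-3-[(dimethylamino)methyl]-5-{[(triethylsilyl)oxy]methyl}-4-vinyldihydrofuran-2(3H)-one | CC[Si](CC)(CC)OC[C@H]1OC(=O)[C@@H](CN(C)C)[C@@H]1C=C | intermediate
7 | (3R,4R,5S)-4-(1,2-dihydroxyethyl)-3-[(dimethylamino)methyl]-5-{[(triethylsilyl)oxy]methyl}dihydrofuran-2(3H)-one (both carbinol epimers) | CC[Si](CC)(CC)OC[C@H]1OC(=O)[C@@H](CN(C)C)[C@@H]1C(O)CO | intermediate (not isolated)
8 | (2S,3S,4R)-4-[(dimethylamino)methyl]-5-oxo-2-{[(triethylsilyl)oxy]methyl}tetrahydrofuran-3-carbaldehyde | CC[Si](CC)(CC)OC[C@H]1OC(=O)[C@@H](CN(C)C)[C@@H]1C=O | intermediate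
9 | acetone | CC(C)=O | starting material
10 | (3R,4R,5S)-3-[(dimethylamino)methyl]-4-[(1R)-1-hydroxy-3-oxobutyl]-5-{[(triethylsilyl)oxy]methyl}dihydrofuran-2(3H)-one | CC[Si](CC)(CC)OC[C@H]1OC(=O)[C@@H](CN(C)C)[C@@H]1[C@H](O)CC(C)=O | intermediate
11 | (3R,4S,5S)-3-[(dimethylamino)methyl]-4-{(1R)-3-oxo-1-[(triethylsilyl)oxy]butyl}-5-{[(triethylsilyl)oxy]methyl}dihydrofuran-2(3H)-one | CC[Si](CC)(CC)OC[C@H]1OC(=O)[C@@H](CN(C)C)[C@@H]1[C@H](O[Si](CC)(CC)CC)CC(C)=O | intermediate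
12 | dimethyl{[(2S,3S,4R)-4-[(dimethylamino)methyl]-5-oxo-3-{(1R)-3-oxo-1-[(triethylsilyl)oxy]butyl}tetrahydrofuran-2-yl]methoxy}sulfonium chloride | C[S+](C)OC[C@H]1OC(=O)[C@@H](CN(C)C)[C@@H]1[C@H](O[Si](CC)(CC)CC)CC(C)=O.[Cl-] | intermediate (not isolated)
13 | (2S,3S,4R)-4-[(dimethylamino)methyl]-5-oxo-3-{(1R)-3-oxo-1-[(triethylsilyl)oxy]butyl}tetrahydrofuran-2-carbaldehyde | O=C[C@H]1OC(=O)[C@@H](CN(C)C)[C@@H]1[C@H](O[Si](CC)(CC)CC)CC(C)=O | intermediate
14 | (triphenylphosphoranylidene)acetaldehyde | O=CC=P(c1ccccc1)(c1ccccc1)c1ccccc1 | starting material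
15 | (E)-3-[(2R,3S,4R)-4-[(dimethylamino)methyl]-5-oxo-3-{(1R)-3-oxo-1-[(triethylsilyl)oxy]butyl}tetrahydrofuran-2-yl]acrylaldehyde | O=C/C=C/[C@H]1OC(=O)[C@@H](CN(C)C)[C@@H]1[C@H](O[Si](CC)(CC)CC)CC(C)=O | intermediate
16 | (Z)-3-[(2S,3S,4R)-4-[(dimethylamino)methyl]-5-oxo-3-{(1R)-3-oxo-1-[(triethylsilyl)oxy]butyl}tetrahydrofuran-2-yl]-2-iodoacrylaldehyde | I/C(C=O)=C\[C@H]1OC(=O)[C@@H](CN(C)C)[C@@H]1[C@H](O[Si](CC)(CC)CC)CC(C)=O | intermediate
17 | (3R,4S,5S)-3-[(dimethylamino)methyl]-5-[(Z)-3-hydroxy-2-iodoprop-1-en-1-yl]-4-{(1R)-3-oxo-1-[(triethylsilyl)oxy]butyl}dihydrofuran-2(3H)-one | I/C(CO)=C\[C@H]1OC(=O)[C@@H](CN(C)C)[C@@H]1[C@H](O[Si](CC)(CC)CC)CC(C)=O | intermediate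
18 | (3R,4S,5S)-5-[(Z)-3-{[tert-butyl(diphenyl)silyl]oxy}-2-iodoprop-1-en-1-yl]-3-[(dimethylamino)methyl]-4-{(1R)-3-oxo-1-[(triethylsilyl)oxy]butyl}dihydrofuran-2(3H)-one | I/C(CO[Si](c2ccccc2)(c2ccccc2)C(C)(C)C)=C\[C@H]1OC(=O)[C@@H](CN(C)C)[C@@H]1[C@H](O[Si](CC)(CC)CC)CC(C)=O | intermediate
19 | prop-2-yn-1-ol | C#CCO | starting material
20 | (3R,4S,5R)-5-[(E)-2-({[tert-butyl(diphenyl)silyl]oxy}methyl)-5-hydroxypent-1-en-3-yn-1-yl]-3-[(dimethylamino)methyl]-4-{(1R)-3-oxo-1-[(triethylsilyl)oxy]butyl}dihydrofuran-2(3H)-one | OCC#C/C(CO[Si](c2ccccc2)(c2ccccc2)C(C)(C)C)=C\[C@H]1OC(=O)[C@@H](CN(C)C)[C@@H]1[C@H](O[Si](CC)(CC)CC)CC(C)=O | intermediate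
21 | (E)-4-({[tert-butyl(diphenyl)silyl]oxy}methyl)-5-[(2R,3S,4R)-4-[(dimethylamino)methyl]-5-oxo-3-{(1R)-3-oxo-1-[(triethylsilyl)oxy]butyl}tetrahydrofuran-2-yl]pent-4-en-2-ynal | O=CC#C/C(CO[Si](c2ccccc2)(c2ccccc2)C(C)(C)C)=C\[C@H]1OC(=O)[C@@H](CN(C)C)[C@@H]1[C@H](O[Si](CC)(CC)CC)CC(C)=O | intermediate
22 | (6R,7S,8R,10R,11R)-15-{[tert-butyl(diphenyl)silyl]oxy}-13-(dimethylamino)-10-hydroxy-1-oxo-8-[(triethylsilyl)oxy]germacr-4-en-2-yn-12,6-olide (C3 and C6 cis on C4=C5) | O=C1C#C/C(CO[Si](c2ccccc2)(c2ccccc2)C(C)(C)C)=C\[C@H]2OC(=O)[C@@H](CN(C)C)[C@@H]2[C@H](O[Si](CC)(CC)CC)C[C@@]1(C)O | intermediate (not isolated)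
23 | (4Z,6R,7S,8R,10R,11R)-15-{[tert-butyl(diphenyl)silyl]oxy}-13-(dimethylamino)-3,10-epoxy-1-oxo-8-[(triethylsilyl)oxy]germacra-2,4-dien-12,6-olide | CC[Si](CC)(CC)O[C@@H]1C[C@@]2(C)OC(=CC2=O)/C(CO[Si](c3ccccc3)(c3ccccc3)C(C)(C)C)=C\[C@H]2OC(=O)[C@@H](CN(C)C)[C@@H]21 | intermediate
24 | (4Z,6R,7R,8R,10R,11R)-15-{[tert-butyl(diphenyl)silyl]oxy}-13-(dimethylamino)-3,10-epoxy-8-hydroxy-1-oxogermacra-2,4-dien-12,6-olide | O[C@@H]1C[C@@]2(C)OC(=CC2=O)/C(CO[Si](c3ccccc3)(c3ccccc3)C(C)(C)C)=C\[C@H]2OC(=O)[C@@H](CN(C)C)[C@@H]21 | intermediate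
25 | methacrylic anhydride | C=C(C)C(=O)OC(=O)C(C)=C | starting material
26 | (4Z,6R,7R,8R,10R,11R)-15-{[tert-butyl(diphenyl)silyl]oxy}-13-(dimethylamino)-3,10-epoxy-8-(methacryloyloxy)-1-oxogermacra-2,4-dien-12,6-olide | C=C(C)C(=O)O[C@@H]1C[C@@]2(C)OC(=CC2=O)/C(CO[Si](c3ccccc3)(c3ccccc3)C(C)(C)C)=C\[C@H]2OC(=O)[C@@H](CN(C)C)[C@@H]21 | intermediate
27 | (4Z,6R,7R,8R,10R,11R)-15-{[tert-butyl(diphenyl)silyl]oxy}-3,10-epoxy-8-(methacryloyloxy)-1-oxo-13-(trimethylammonio)germacra-2,4-dien-12,6-olide iodide | C=C(C)C(=O)O[C@@H]1C[C@@]2(C)OC(=CC2=O)/C(CO[Si](c3ccccc3)(c3ccccc3)C(C)(C)C)=C\[C@H]2OC(=O)[C@@H](C[N+](C)(C)C)[C@@H]21.[I-] | intermediate (not isolated)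
28 | (4Z,6R,7R,8R,10R)-15-{[tert-butyl(diphenyl)silyl]oxy}-3,10-epoxy-8-(methacryloyloxy)-1-oxogermacra-2,4,11(13)-trien-12,6-olide | C=C(C)C(=O)O[C@@H]1C[C@@]2(C)OC(=CC2=O)/C(CO[Si](c3ccccc3)(c3ccccc3)C(C)(C)C)=C\[C@H]2OC(=O)C(=C)[C@@H]21 | intermediate
29 | (4Z,6R,7R,8R,10R)-3,10-epoxy-15-hydroxy-8-(methacryloyloxy)-1-oxogermacra-2,4,11(13)-trien-12,6-olide | C=C(C)C(=O)O[C@@H]1C[C@@]2(C)OC(=CC2=O)/C(CO)=C\[C@H]2OC(=O)C(=C)[C@@H]21 | target

**Step count and risk**
Total step count: 17. Longest linear sequence: 17 steps (from 1).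

Steps most likely to fail:

1. Step 13 (key step). The macrocyclising C–C bond formation may lose to redox isomerisation of the ynal or to oligomerisation, and the ketone face may be attacked with poor selectivity. The fallback sets out from 18 and comes back at 23. CeCl3-mediated addition of ethynylmagnesium bromide to the C10 ketone of 18 (THF, −78 °C) makes the C1–C10 bond first and should give, after separation of the C10 epimers, the (10R)-propargylic alcohol (3R,4S,5S)-5-[(Z)-3-{[tert-butyl(diphenyl)silyl]oxy}-2-iodoprop-1-en-1-yl]-3-[(dimethylamino)methyl]-4-{(1R,3R)-3-hydroxy-3-methyl-1-[(triethylsilyl)oxy]pent-4-yn-1-yl}dihydrofuran-2(3H)-one F1. An intramolecular carbonylative Sonogashira coupling (Pd(PPh3)2Cl2, CuI, CO 1 atm, Et3N, THF, high dilution) then inserts C3 as carbon monoxide and closes the ten-membered ring to the macrocyclic 4-hydroxy-2-ynone (4Z,6R,7S,8R,10R,11R)-15-{[tert-butyl(diphenyl)silyl]oxy}-13-(dimethylamino)-10-hydroxy-3-oxo-8-[(triethylsilyl)oxy]germacr-4-en-1-yn-12,6-olide F2. Conjugate addition of Et2NH (THF, rt) gives the enaminone, the 1-(diethylamino)-1-ene analogue of that ynone, F3. Mild aqueous acid (1 M oxalic acid, THF, 0 °C) hydrolyses the enamine to the C1 ketone and lets the C10 hydroxyl condense onto C3 with loss of water, which returns 23.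

2. Step 4. The enolisable β-acyloxy aldehyde may undergo β-elimination with opening of the lactone, or the substrate may oppose the catalyst so that the aldehyde face is poorly differentiated. The fallback sets out from 8 and comes back at 11. Reagent-controlled methallylation with B-methallyldiisopinocampheylborane made from (+)-B-methoxydiisopinocampheylborane and methallylmagnesium chloride (Et2O, −78 °C, ethanolamine work-up) should give the homoallylic alcohol (3R,4R,5S)-3-[(dimethylamino)methyl]-4-[(1R)-1-hydroxy-3-methylbut-3-en-1-yl]-5-{[(triethylsilyl)oxy]methyl}dihydrofuran-2(3H)-one F4. Silylation (TESCl, imidazole, DMF) gives its triethylsilyl ether (3R,4S,5S)-3-[(dimethylamino)methyl]-4-{(1R)-3-methyl-1-[(triethylsilyl)oxy]but-3-en-1-yl}-5-{[(triethylsilyl)oxy]methyl}dihydrofuran-2(3H)-one F5. Lemieux–Johnson cleavage of the 1,1-disubstituted alkene (OsO4 cat., NaIO4, 2,6-lutidine, dioxane/H2O) gives the methyl ketone 11.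

3. Step 8. Under the basic iodination conditions C6 may epimerise by γ-deprotonation of the γ-acyloxy enal, and the double-bond geometry may be poorly controlled. The fallback sets out from 13 and comes back at 16. Addition of ethynylmagnesium bromide (1.05 equiv, THF, −78 °C) to the aldehyde gives the propargylic alcohol (3R,4S,5S)-3-[(dimethylamino)methyl]-5-(1-hydroxyprop-2-yn-1-yl)-4-{(1R)-3-oxo-1-[(triethylsilyl)oxy]butyl}dihydrofuran-2(3H)-one F6 (both carbinol epimers). A halogen-intercepted Meyer–Schuster rearrangement (Ph3PAuNTf2 and MoO2(acac)2 cat., N-iodosuccinimide, CH2Cl2, rt) converts it under non-basic conditions into the Z α-iodoenal 16.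

**Further compounds**
F1 | step 13 | (3R,4S,5S)-5-[(Z)-3-{[tert-butyl(diphenyl)silyl]oxy}-2-iodoprop-1-en-1-yl]-3-[(dimethylamino)methyl]-4-{(1R,3R)-3-hydroxy-3-methyl-1-[(triethylsilyl)oxy]pent-4-yn-1-yl}dihydrofuran-2(3H)-one | I/C(CO[Si](c2ccccc2)(c2ccccc2)C(C)(C)C)=C\[C@H]1OC(=O)[C@@H](CN(C)C)[C@@H]1[C@H](O[Si](CC)(CC)CC)C[C@@](C)(O)C#C
F2 | step 13 | (4Z,6R,7S,8R,10R,11R)-15-{[tert-butyl(diphenyl)silyl]oxy}-13-(dimethylamino)-10-hydroxy-3-oxo-8-[(triethylsilyl)oxy]germacr-4-en-1-yn-12,6-olide | O=C1/C(CO[Si](c2ccccc2)(c2ccccc2)C(C)(C)C)=C\[C@H]2OC(=O)[C@@H](CN(C)C)[C@@H]2[C@H](O[Si](CC)(CC)CC)C[C@@](C)(O)C#C1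
F3 | step 13 | (4Z,6R,7S,8R,10R,11R)-15-{[tert-butyl(diphenyl)silyl]oxy}-1-(diethylamino)-13-(dimethylamino)-10-hydroxy-3-oxo-8-[(triethylsilyl)oxy]germacra-1,4-dien-12,6-olide | O=C1/C(CO[Si](c2ccccc2)(c2ccccc2)C(C)(C)C)=C\[C@H]2OC(=O)[C@@H](CN(C)C)[C@@H]2[C@H](O[Si](CC)(CC)CC)C[C@@](C)(O)C(N(CC)CC)=C1
F4 | step 4 | (3R,4R,5S)-3-[(dimethylamino)methyl]-4-[(1R)-1-hydroxy-3-methylbut-3-en-1-yl]-5-{[(triethylsilyl)oxy]methyl}dihydrofuran-2(3H)-one | CC[Si](CC)(CC)OC[C@H]1OC(=O)[C@@H](CN(C)C)[C@@H]1[C@H](O)CC(C)=C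
F5 | step 4 | (3R,4S,5S)-3-[(dimethylamino)methyl]-4-{(1R)-3-methyl-1-[(triethylsilyl)oxy]but-3-en-1-yl}-5-{[(triethylsilyl)oxy]methyl}dihydrofuran-2(3H)-one | CC[Si](CC)(CC)OC[C@H]1OC(=O)[C@@H](CN(C)C)[C@@H]1[C@H](O[Si](CC)(CC)CC)CC(C)=C
F6 | step 8 | (3R,4S,5S)-3-[(dimethylamino)methyl]-5-(1-hydroxyprop-2-yn-1-yl)-4-{(1R)-3-oxo-1-[(triethylsilyl)oxy]butyl}dihydrofuran-2(3H)-one | C#CC(O)[C@H]1OC(=O)[C@@H](CN(C)C)[C@@H]1[C@H](O[Si](CC)(CC)CC)CC(C)=O
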